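## Numbering of the compounds

1 2,4,6-trihydroxybenzaldehyde · 2 its 4-O-benzyl ether · 3 the 4-O-benzyl 6-O-methyl ether · 4 the fully protected aldehyde (OBn, OMe, OTIPS) · 5 the (E)-cinnamate · 6 the (E)-cinnamyl alcohol · 7 the methyl carbonate · 8 N-methylbut-3-en-1-amine · 9 the (S)-diene amine · 10 its ammonium tosylate · 11 the tetrahydropyridinium tosylate · 12 the (S)-tetrahydropyridine · 13 the (S)-piperidine · 14 the phenol · 15 the iodophenol · 16 phenylacetylene · 17 the aryl alkynyl ketone · 18 the 7-O-TIPS flavone · 19 the target.

Ring A carbons are called by their flavone numbers (C4a, C5, C6, C7, C8, C8a) in every intermediate; piperidine atoms are primed.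

## Analysis of the target

Target 19 is a flavone: ring A (C4a, C5, C6, C7, C8, C8a) is fused to the pyranone ring C (O1, C2, C3, C4), and the phenyl ring B sits on C2. Ring A is a phloroglucinol-type ring whose three oxygens are all different: a methyl ether at C5, a free phenol at C7 and the ring C oxygen at C8a, with hydrogen only at C8. C6, between C5 and C7, carries the only stereocentre, C2′ of an N-methylpiperidine, of S configuration; nothing has to be related to it, but it must be made as one enantiomer. This centre is benzylic and α to nitrogen on a very electron-rich ring. Acid can ionise the C2′–N bond, and heat with a free ortho or para phenol can open the ring to a quinone methide and reclose it, so the centre can be racemised; the basic tertiary amine also binds to transition metals. The hard points are therefore the hindered C6–C2′ bond with its stereocentre, the differentiation of three phloroglucinol oxygens, and the choice of C4a over C8 when ring C is annulated. The strategy rests on the piperidine: its C3′–C4′ bond is far from every functional group, and if it is taken as an alkene, C2′ becomes the branched carbon of an allylic amine that already carries the N-methyl group, so the ring can be closed by olefin metathesis after C6–C2′ and the stereocentre have been set in an acyclic, catalyst-controlled step.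

## Retrosynthetic reasoning

**19 ⇒ 18.** Only the O7–Si bond is cut. The silyl ether keeps O7 distinct from O8a to the end and is removed last under buffered fluoride, so the free 7-phenol, which could assist opening at C2′, exists only in the final product.

**18 ⇒ 15 + 16.** Ring C is cut at C4a–C4, C4–C3 and O1–C2. This takes the whole pyranone back to an ortho-iodophenol, the terminal alkyne 16 and a one-carbon carbonyl unit brought in by carbonylation. It is preferred to stepwise acylation chemistry because it needs no strong base or acid next to C2′. The forward reaction has to insert the carbonyl at the hindered C4a position and close in the 6-endo sense through the ynone 17.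

**15 ⇒ 14.** The C4a–I bond is cut. Both open ring positions of 14 are ortho to the free O8a phenol, so the forward iodination must choose C4a over C8. The bulky silyl ether on O7 next to C8 is what the choice relies on.

**14 ⇒ 13 ⇒ 12.** The benzyl group on O8a is cut by hydrogenolysis, and the C3′–C4′ single bond is traced back to the alkene of 12. The two reductions are kept apart: the alkene is saturated first on platinum, which is least prone to move the double bond towards C2′ or to cleave the allylic C2′–N bond, and only then is the benzyl ether removed on palladium.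

**12 ⇒ 9 (key disconnection).** The C3′=C4′ bond is cut to give the diene 9, which is closed as its ammonium salt 10 to the salt 11. The cut is placed here because it is the only ring bond whose formation touches neither nitrogen nor the stereocentre, and because both alkene partners are monosubstituted and lead to an unstrained six-membered ring. The gain is that the piperidine needs no nitrogen protecting group and that C2′ is set earlier, in an open chain.

**9 ⇒ 7 + 8.** The C2′–N bond is cut. A branch-selective, enantioselective allylic amination of the cinnamyl carbonate 7 with the secondary amine 8 forms this bond, the stereocentre and the complete N-substitution in one step. The catalyst has to override the steric demand of the 2,6-disubstituted aryl ring and the tendency of so electron-rich a carbonate to react without it.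

**7 ⇒ 6 ⇒ 5 ⇒ 4.** The carbonate is an activated form of the alcohol 6, which comes from the ester 5 by hydride reduction. The C=C bond of 5 is cut by a Wittig disconnection back to the aldehyde 4. A neutral stabilised ylide is chosen so that the aryl silyl ether is not exposed to alkoxide.

**4 ⇒ 3 ⇒ 2 ⇒ 1.** The three O–C and O–Si bonds are cut in the order silyl, methyl, benzyl. In 1 the para hydroxyl is the most acidic and is not hydrogen-bonded to the formyl group, so it is benzylated first. The two ortho hydroxyls of 2 are equivalent, and after one is methylated the other is held in a hydrogen bond, so methylation stops at 3. The last hydroxyl is silylated.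

## Alternatives that were turned down

**Alternative 1: intramolecular ester Wittig at C2–C3.** Ring C is cut at C2=C3. In the forward direction the acyl ylide A1, which carries benzoates on O7 and O8a, is heated; the ylide carbon C3 attacks the O8a benzoate carbonyl and olefination gives the flavone benzoate A2. In its favour, the closure is metal-free, needs no carbon monoxide, and its regiochemistry is fixed by the position of the acyl group; on the hindered C4a position it avoids an oxidative addition and is here stronger than the chosen end game. Against it, A1 needs an acetyl group at C4a, then α-halogenation and phosphonium salt formation in a molecule that holds a nucleophilic tertiary amine and an electron-rich ring, so self-quaternisation and nuclear halogenation at C8 compete. The olefination of an ester carbonyl needs prolonged heating, which is the condition under which C2′ can open and reclose. It takes about six operations for ring C where the chosen route takes three, and it leaves the origin of the piperidine and of C2′ open. The chosen strategy offers a short ring C sequence at low temperature and a defined answer for the stereocentre.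

**Alternative 2: ring A by Dieckmann-type closure of a pyranone.** Ring A is cut at C6–C7. Base makes the ketone α-carbon C6 of the 3-acyl-4-pyranone A3 attack its side-chain ester carbon C7, and enolisation gives the 5,7-dihydroxyflavone A4 with an N-Boc piperidine. In its favour, every ring A substituent is placed by construction, the C6–C2′ bond and the stereocentre come with the side chain, and no arene regiochemistry arises; on the C4a versus C8 question it is stronger than the chosen route. Against it, A4 has both phenols free, and the one that must be methylated, O5, is the hydrogen-bonded and less reactive one, so a protect–methylate–deprotect sequence is needed. The nucleophilic carbon C6 is α to a ketone and β to the carbamate nitrogen, so the enolate can expel nitrogen (E1cB), open the piperidine and lose C2′. The Boc group must still be exchanged for methyl in the presence of the flavone, and A3 itself is a multi-step polycarbonyl assembly. The chosen strategy keeps the oxygens differentiated from the second step and never places a carbanion next to C2′.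

**Alternative 3: three-component carbonylative annulation as the central step.** Ring C is cut at C4a–C4, C4–C3 and O1–C2, and the forward step joins the iodophenol 15, a carbonyl unit and 16 under zerovalent palladium to give A5, which is identical with 18. It is the most convergent ring C construction, and on ring C it is exactly as strong as the chosen route, since the chosen route uses it as step 12. As the organising idea it was turned down because it only moves the problem: the fully substituted, enantiopure iodophenol 15 still has to be made, and the disconnection says nothing about C6–C2′, the stereocentre or the piperidine. The chosen strategy supplies that answer and keeps this annulation as a supporting step.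

Key step: step 8

Assumption: the (Sa,S,S) antipode of the phosphoramidite is taken to give the S amine, following the usual facial model for iridium-catalysed amination of cinnamyl carbonates; if the sense is reversed for this ring, the mirror-image ligand is used and nothing else changes.

## Route

Step 1
Reactants: 1 2,4,6-trihydroxybenzaldehyde
Product: 2 4-(benzyloxy)-2,6-dihydroxybenzaldehyde
Conditions: BnBr (1.0 equiv), KHCO3 (1.1 equiv), DMF, rt
Reagents that add atoms: benzyl bromide, BrCc1ccccc1
Why: Williamson etherification; the para hydroxyl is the most acidic and is not engaged in a hydrogen bond to the formyl oxygen, so a weak base and one equivalent of halide should alkylate it first.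

Step 2
Reactants: 2 4-(benzyloxy)-2,6-dihydroxybenzaldehyde
Product: 3 4-(benzyloxy)-2-hydroxy-6-methoxybenzaldehyde
Conditions: MeI (1.05 equiv), K2CO3 (1.1 equiv), acetone, rt
Reagents that add atoms: iodomethane, CI
Why: Williamson O-methylation; the two ortho hydroxyls are equivalent, and after the first is methylated the second is held in a hydrogen bond to the formyl oxygen and is much less nucleophilic, so the reaction should stop at the monoether.

Step 3
Reactants: 3 4-(benzyloxy)-2-hydroxy-6-methoxybenzaldehyde
Product: 4 4-(benzyloxy)-2-methoxy-6-(triisopropylsilyloxy)benzaldehyde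
Conditions: i-Pr3SiOTf (1.2 equiv), 2,6-lutidine (1.5 equiv), CH2Cl2, 0 °C
Reagents that add atoms: triisopropylsilyl trifluoromethanesulfonate, CC(C)[Si](OS(=O)(=O)C(F)(F)F)(C(C)C)C(C)C
Why: O-silylation with a silyl triflate, which is reactive enough for a hydrogen-bonded, hindered phenol; the hindered base does not add to the aldehyde.

Step 4
Reactants: 4 4-(benzyloxy)-2-methoxy-6-(triisopropylsilyloxy)benzaldehyde
Product: 5 ethyl (E)-3-[4-(benzyloxy)-2-methoxy-6-(triisopropylsilyloxy)phenyl]prop-2-enoate
Conditions: Ph3P=CHCO2Et (1.5 equiv), toluene, 110 °C
Reagents that add atoms: ethyl (triphenylphosphoranylidene)acetate, CCOC(=O)C=P(c1ccccc1)(c1ccccc1)c1ccccc1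
Why: Wittig olefination with a stabilised ylide, which gives the E alkene and runs without added base, so the aryl silyl ether is not attacked; heating compensates for the hindered, electron-rich aldehyde.

Step 5
Reactants: 5 ethyl (E)-3-[4-(benzyloxy)-2-methoxy-6-(triisopropylsilyloxy)phenyl]prop-2-enoate
Product: 6 (E)-3-[4-(benzyloxy)-2-methoxy-6-(triisopropylsilyloxy)phenyl]prop-2-en-1-ol
Conditions: i-Bu2AlH (2.5 equiv), CH2Cl2, −78 °C; aq. potassium sodium tartrate
Reagents that add atoms: none
Why: 1,2-reduction of an α,β-unsaturated ester with an aluminium hydride gives the allylic alcohol without touching the alkene, the benzyl ether or the silyl ether.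

Step 6
Reactants: 6 (E)-3-[4-(benzyloxy)-2-methoxy-6-(triisopropylsilyloxy)phenyl]prop-2-en-1-ol
Product: 7 (E)-3-[4-(benzyloxy)-2-methoxy-6-(triisopropylsilyloxy)phenyl]prop-2-en-1-yl methyl carbonate
Conditions: ClCO2Me (1.5 equiv), pyridine (3 equiv), CH2Cl2, 0 °C
Reagents that add atoms: methyl chloroformate, COC(=O)Cl
Why: O-acylation of a primary alcohol with a chloroformate; the basic medium keeps the acid-sensitive, electron-rich cinnamyl system from ionising, and the carbonate is used without long storage.

Step 7
Reactants: 7 (E)-3-[4-(benzyloxy)-2-methoxy-6-(triisopropylsilyloxy)phenyl]prop-2-en-1-yl methyl carbonate; 8 N-methylbut-3-en-1-amine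
Product: 9 (S)-N-{1-[4-(benzyloxy)-2-methoxy-6-(triisopropylsilyloxy)phenyl]prop-2-en-1-yl}-N-methylbut-3-en-1-amine
Conditions: [Ir(cod)Cl]2 (2 mol %), (Sa,S,S)-O,O′-(1,1′-binaphthalene-2,2′-diyl) N,N-bis[1-(2-methoxyphenyl)ethyl]phosphoramidite (4 mol %), 1,5,7-triazabicyclo[4.4.0]dec-5-ene (8 mol %), 8 (1.3 equiv), THF, rt
Reagents that add atoms: none
Why: Iridium-catalysed branch-selective asymmetric allylic amination of a cinnamyl carbonate with a secondary amine; the cyclometalated iridium–phosphoramidite complex ionises the carbonate to an allyl complex and the amine attacks the aryl-bearing terminus anti to the metal. The chiral ligand decides the face and so sets C2′ as S, and the 2-methoxyphenyl variant of the ligand is chosen because it is the one suited to ortho-substituted aryl groups.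

Step 8
Reactants: 9 (S)-N-{1-[4-(benzyloxy)-2-methoxy-6-(triisopropylsilyloxy)phenyl]prop-2-en-1-yl}-N-methylbut-3-en-1-amine
Product: 12 (S)-2-[4-(benzyloxy)-2-methoxy-6-(triisopropylsilyloxy)phenyl]-1-methyl-1,2,5,6-tetrahydropyridine, via diene ammonium tosylate 10 (not isolated), via tetrahydropyridinium tosylate 11 (not isolated)
Conditions: p-TsOH (1.05 equiv), CH2Cl2, rt; then second-generation Grubbs catalyst RuCl2(=CHPh)(H2IMes)(PCy3) (5 mol %), CH2Cl2 (0.005 M), 40 °C, short reaction time; aq. NaHCO3
Reagents that add atoms: none
Why: Ring-closing olefin metathesis of a diene amine as its ammonium salt, a known route to 1,2,5,6-tetrahydropyridines. Protonation to 10 removes the nitrogen lone pair that would otherwise bind to ruthenium. The benzylidene initiates on the less hindered butenyl alkene, the new alkylidene adds to the vinyl group on C2′ in a [2+2] cycloaddition, and cycloreversion of the ruthenacyclobutane forms C3′=C4′ and releases ethylene, which leaves the solution and drives the reaction. The six-membered ring closes by joining the two terminal alkene carbons of a 1,7-diene; it is unstrained and its alkene is necessarily cis. No stereocentre is formed, and C2′ takes part in no bond that is made or broken, so its configuration should be carried through into 11 and, after basification, into 12. The step needs cyclisation to win over cross-metathesis oligomerisation, which high dilution secures. It also needs the alkene to stay at C3′–C4′, because migration into conjugation with C2′ would erase the stereocentre; a short reaction time and the acidic medium, in which ruthenium hydrides do not persist, work against that. Only one equivalent of acid is used so that the electron-rich benzylic C2′–N bond is not ionised.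

Step 9
Reactants: 12 (S)-2-[4-(benzyloxy)-2-methoxy-6-(triisopropylsilyloxy)phenyl]-1-methyl-1,2,5,6-tetrahydropyridine
Product: 13 (S)-2-[4-(benzyloxy)-2-methoxy-6-(triisopropylsilyloxy)phenyl]-1-methylpiperidine
Conditions: H2 (1 atm), PtO2 (5 mol %), EtOAc, rt
Reagents that add atoms: none
Why: Heterogeneous hydrogenation of a cis-disubstituted alkene; platinum is chosen because it is far less prone than palladium to double-bond migration and to hydrogenolysis of the allylic, benzylic C2′–N bond, and it leaves the benzyl ether in place.

Step 10
Reactants: 13 (S)-2-[4-(benzyloxy)-2-methoxy-6-(triisopropylsilyloxy)phenyl]-1-methylpiperidine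
Product: 14 3-methoxy-4-[(S)-1-methylpiperidin-2-yl]-5-(triisopropylsilyloxy)phenol
Conditions: H2 (1 atm), 10% Pd/C, EtOH, rt
Reagents that add atoms: none
Why: Hydrogenolysis of an aryl benzyl ether; without added acid the ring C2′–N bond, shielded by two ortho substituents, should be cleaved much more slowly than the O-benzyl bond, and the silyl ether is inert.

Step 11
Reactants: 14 3-methoxy-4-[(S)-1-methylpiperidin-2-yl]-5-(triisopropylsilyloxy)phenol
Product: 15 2-iodo-3-methoxy-4-[(S)-1-methylpiperidin-2-yl]-5-(triisopropylsilyloxy)phenol
Conditions: N-iodosuccinimide (1.0 equiv), CH2Cl2, −40 → 0 °C, dark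
Reagents that add atoms: N-iodosuccinimide, O=C1CCC(=O)N1I
Why: Electrophilic aromatic iodination ortho to a free phenol; both open positions are ortho to the O8a hydroxyl, but C8 lies next to the triisopropylsilyl ether, whose isopropyl groups are pushed towards it by the neighbouring piperidine, so iodine should enter at C4a between the hydroxyl and the methoxy group. Low temperature and one equivalent limit di-iodination and oxidation at nitrogen.

Step 12
Reactants: 15 2-iodo-3-methoxy-4-[(S)-1-methylpiperidin-2-yl]-5-(triisopropylsilyloxy)phenol; 16 phenylacetylene
Product: 18 5-methoxy-6-[(S)-1-methylpiperidin-2-yl]-7-(triisopropylsilyloxy)flavone, via aryl alkynyl ketone 17 (not isolated)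
Conditions: PdCl2(PPh3)2 (5 mol %), dppp (5 mol %), thiourea (5 mol %), DBU (2 equiv), 16 (1.5 equiv), CO (1 atm), Et2NH, 40 °C
Reagents that add atoms: carbon monoxide, [C-]#[O+]
Why: Palladium-catalysed carbonylative coupling and cyclisation of an ortho-iodophenol with a terminal alkyne, a known flavone synthesis; oxidative addition of C4a–I to zerovalent palladium, CO insertion and coupling with the alkyne give ynone 17, and in diethylamine the phenol adds to the activated triple bond in the 6-endo sense to give the pyranone and not the 5-exo aurone. The silyl ether on O7 leaves O8a as the only phenol, and the low temperature protects C2′.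

Step 13
Reactants: 18 5-methoxy-6-[(S)-1-methylpiperidin-2-yl]-7-(triisopropylsilyloxy)flavone
Product: 19 7-hydroxy-5-methoxy-6-[(S)-1-methylpiperidin-2-yl]-2-phenyl-4H-chromen-4-one
Conditions: Bu4NF (1.2 equiv), AcOH (1.2 equiv), THF, 0 °C
Reagents that add atoms: none
Why: Fluoride cleavage of an aryl silyl ether, driven by the Si–F bond; buffering with acetic acid delivers the phenol and not the phenoxide, so the ortho-hydroxybenzylic amine is not exposed to base.

## Compound list

1 | 2,4,6-trihydroxybenzaldehyde | O=Cc1c(O)cc(O)cc1O | starting material
2 | 4-(benzyloxy)-2,6-dihydroxybenzaldehyde | O=Cc1c(O)cc(OCc2ccccc2)cc1O | intermediate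
3 | 4-(benzyloxy)-2-hydroxy-6-methoxybenzaldehyde | COc1cc(OCc2ccccc2)cc(O)c1C=O | intermediate
4 | 4-(benzyloxy)-2-methoxy-6-(triisopropylsilyloxy)benzaldehyde | COc1cc(OCc2ccccc2)cc(O[Si](C(C)C)(C(C)C)C(C)C)c1C=O | intermediate
5 | ethyl (E)-3-[4-(benzyloxy)-2-methoxy-6-(triisopropylsilyloxy)phenyl]prop-2-enoate | COc1cc(OCc2ccccc2)cc(O[Si](C(C)C)(C(C)C)C(C)C)c1/C=C/C(=O)OCC | intermediate
6 | (E)-3-[4-(benzyloxy)-2-methoxy-6-(triisopropylsilyloxy)phenyl]prop-2-en-1-ol | COc1cc(OCc2ccccc2)cc(O[Si](C(C)C)(C(C)C)C(C)C)c1/C=C/CO | intermediate
7 | (E)-3-[4-(benzyloxy)-2-methoxy-6-(triisopropylsilyloxy)phenyl]prop-2-en-1-yl methyl carbonate | COc1cc(OCc2ccccc2)cc(O[Si](C(C)C)(C(C)C)C(C)C)c1/C=C/COC(=O)OC | intermediate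
8 | N-methylbut-3-en-1-amine | CNCCC=C | starting material
9 | (S)-N-{1-[4-(benzyloxy)-2-methoxy-6-(triisopropylsilyloxy)phenyl]prop-2-en-1-yl}-N-methylbut-3-en-1-amine | COc1cc(OCc2ccccc2)cc(O[Si](C(C)C)(C(C)C)C(C)C)c1[C@H](C=C)N(C)CCC=C | intermediate
10 | p-toluenesulfonate salt of 9 (diene ammonium tosylate) | COc1cc(OCc2ccccc2)cc(O[Si](C(C)C)(C(C)C)C(C)C)c1[C@H](C=C)[NH+](C)CCC=C.Cc1ccc(S(=O)(=O)[O-])cc1 | intermediate
11 | (S)-2-[4-(benzyloxy)-2-methoxy-6-(triisopropylsilyloxy)phenyl]-1-methyl-1,2,5,6-tetrahydropyridinium p-toluenesulfonate | COc1cc(OCc2ccccc2)cc(O[Si](C(C)C)(C(C)C)C(C)C)c1[C@@H]3C=CCC[NH+]3C.Cc1ccc(S(=O)(=O)[O-])cc1 | intermediate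
12 | (S)-2-[4-(benzyloxy)-2-methoxy-6-(triisopropylsilyloxy)phenyl]-1-methyl-1,2,5,6-tetrahydropyridine | COc1cc(OCc2ccccc2)cc(O[Si](C(C)C)(C(C)C)C(C)C)c1[C@@H]3C=CCCN3C | intermediate
13 | (S)-2-[4-(benzyloxy)-2-methoxy-6-(triisopropylsilyloxy)phenyl]-1-methylpiperidine | COc1cc(OCc2ccccc2)cc(O[Si](C(C)C)(C(C)C)C(C)C)c1[C@@H]3CCCCN3C | intermediate
14 | 3-methoxy-4-[(S)-1-methylpiperidin-2-yl]-5-(triisopropylsilyloxy)phenol | COc1cc(O)cc(O[Si](C(C)C)(C(C)C)C(C)C)c1[C@@H]3CCCCN3C | intermediate
15 | 2-iodo-3-methoxy-4-[(S)-1-methylpiperidin-2-yl]-5-(triisopropylsilyloxy)phenol | COc1c([C@@H]2CCCCN2C)c(O[Si](C(C)C)(C(C)C)C(C)C)cc(O)c1I | intermediate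
16 | phenylacetylene | C#Cc1ccccc1 | starting material
17 | 1-{6-hydroxy-2-methoxy-3-[(S)-1-methylpiperidin-2-yl]-4-(triisopropylsilyloxy)phenyl}-3-phenylprop-2-yn-1-one | COc1c([C@@H]2CCCCN2C)c(O[Si](C(C)C)(C(C)C)C(C)C)cc(O)c1C(=O)C#Cc1ccccc1 | intermediate
18 | 5-methoxy-6-[(S)-1-methylpiperidin-2-yl]-7-(triisopropylsilyloxy)flavone | COc1c([C@@H]2CCCCN2C)c(O[Si](C(C)C)(C(C)C)C(C)C)cc2oc(-c3ccccc3)cc(=O)c12 | intermediate
19 | 7-hydroxy-5-methoxy-6-[(S)-1-methylpiperidin-2-yl]-2-phenyl-4H-chromen-4-one | COc1c([C@@H]2CCCCN2C)c(O)cc2oc(-c3ccccc3)cc(=O)c12 | target

## Step count and least certain steps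

Total: 13 steps. Longest linear sequence: 13 steps, from 1 to 19; the amine 8 and the alkyne 16 are used as bought.

**Step 8 (key step).** Three things could go wrong. The ruthenium catalyst may be deactivated if protonation of the amine is incomplete. Ruthenium hydrides may move the new alkene towards C2′, which would cost the stereocentre. The acid may ionise the C2′–N bond of the tri-oxygenated benzylic ammonium ion, which would cause racemisation or loss of the amine. The vinyl group next to the 2,6-disubstituted ring may also react slowly enough for oligomerisation to compete. Fallback: close the ring on a non-basic carbamate, setting out from 7 and coming back at 12. The same iridium-catalysed amination of 7, now with but-3-en-1-amine in excess, should give the secondary diene amine F1. Methyl chloroformate and Et3N turn it into the diene methyl carbamate F2. The second-generation Grubbs catalyst in CH2Cl2, without acid, should close it to the N-methoxycarbonyl tetrahydropyridine F3, and LiAlH4 in THF at 0 °C reduces the carbamate to the N-methyl group of 12.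

**Step 7.** The 2,6-disubstituted aryl ring may slow formation of the allyl complex and lower branch and face selectivity. The very electron-rich carbonate may also ionise without the catalyst, which would give racemic or linear amine. Fallback: an auxiliary-controlled addition, setting out from 4 and coming back at 9. Condensation of 4 with (R)-tert-butanesulfinamide and Ti(OEt)4 should give the sulfinyl imine F4. Vinylmagnesium bromide in CH2Cl2 at −78 °C is expected to add through the chelated six-membered transition state to give the (R)-sulfinyl (S)-allylic amine F5. LiN(SiMe3)2 and MeI methylate nitrogen to F6, HCl in MeOH at 0 °C removes the sulfinyl group to give the secondary N-methyl amine F7, and alkylation with 4-bromobut-1-ene (K2CO3, NaI, MeCN) gives 9.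

**Step 9.** Double-bond migration on the metal surface towards C2′ before reduction, or hydrogenolysis of the allylic and benzylic C2′–N bond, would give racemic or ring-opened material. Fallback: metal-free reduction of 12 with diimide, generated from 2-nitrobenzenesulfonylhydrazide and Et3N in CH2Cl2 at rt, which neither isomerises alkenes nor cleaves C–N bonds; it sets out from 12 and comes back at 13 with no new compound.

**Step 11.** Iodination may be poorly regioselective between C4a and C8, because both are ortho to the free phenol and only the steric bias of the silyl ether separates them; over-iodination and oxidation of the amine are further losses. Fallback: directed ortho-metalation, setting out from 14 and coming back at 15. MOMCl and i-Pr2NEt give the methoxymethyl ether F8. n-BuLi and TMEDA in THF (−78 → 0 °C) should lithiate only the position flanked by the two coordinating oxygens (OMOM and OMe), that is C4a, and not the position next to the non-coordinating silyl ether. Quenching with I2 gives the iodo methoxymethyl ether F9, and brief HCl in MeOH removes the acetal to give 15.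

**Step 12.** Oxidative addition at the electron-rich, doubly ortho-substituted C4a–I bond may be slow, so that direct alkyne coupling without CO insertion (leading to a benzofuran) or 5-exo closure competes. Prolonged warming of the para-hydroxybenzylic amine may erode C2′ through reversible quinone-methide ring opening. Fallback: make the acyl bond with a main-group aryl metal, setting out from 15 and coming back at 18. Deprotonation of the phenol with MeMgCl and iodine–magnesium exchange with i-PrMgCl·LiCl in THF at −20 °C, followed by N-methoxy-N-methyl-3-phenylprop-2-ynamide, should give the ynone 17, this time isolated. Et2NH at rt then closes it to 18. No new compound arises.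

## Further compounds

F1 | step 8 | (S)-N-{1-[4-(benzyloxy)-2-methoxy-6-(triisopropylsilyloxy)phenyl]prop-2-en-1-yl}but-3-en-1-amine | COc1cc(OCc2ccccc2)cc(O[Si](C(C)C)(C(C)C)C(C)C)c1[C@H](C=C)NCCC=C
F2 | step 8 | methyl (S)-N-(but-3-en-1-yl)-N-{1-[4-(benzyloxy)-2-methoxy-6-(triisopropylsilyloxy)phenyl]prop-2-en-1-yl}carbamate | COc1cc(OCc2ccccc2)cc(O[Si](C(C)C)(C(C)C)C(C)C)c1[C@H](C=C)N(CCC=C)C(=O)OC
F3 | step 8 | methyl (S)-6-[4-(benzyloxy)-2-methoxy-6-(triisopropylsilyloxy)phenyl]-3,6-dihydropyridine-1(2H)-carboxylate | COc1cc(OCc2ccccc2)cc(O[Si](C(C)C)(C(C)C)C(C)C)c1[C@@H]3C=CCCN3C(=O)OC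
F4 | step 7 | (R,E)-N-[4-(benzyloxy)-2-methoxy-6-(triisopropylsilyloxy)benzylidene]-2-methylpropane-2-sulfinamide | COc1cc(OCc2ccccc2)cc(O[Si](C(C)C)(C(C)C)C(C)C)c1/C=N/[S@](=O)C(C)(C)C
F5 | step 7 | (R)-N-{(S)-1-[4-(benzyloxy)-2-methoxy-6-(triisopropylsilyloxy)phenyl]prop-2-en-1-yl}-2-methylpropane-2-sulfinamide | COc1cc(OCc2ccccc2)cc(O[Si](C(C)C)(C(C)C)C(C)C)c1[C@H](C=C)N[S@](=O)C(C)(C)C
F6 | step 7 | (R)-N-{(S)-1-[4-(benzyloxy)-2-methoxy-6-(triisopropylsilyloxy)phenyl]prop-2-en-1-yl}-N-methyl-2-methylpropane-2-sulfinamide | COc1cc(OCc2ccccc2)cc(O[Si](C(C)C)(C(C)C)C(C)C)c1[C@H](C=C)N(C)[S@](=O)C(C)(C)C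
F7 | step 7 | (S)-1-[4-(benzyloxy)-2-methoxy-6-(triisopropylsilyloxy)phenyl]-N-methylprop-2-en-1-amine | COc1cc(OCc2ccccc2)cc(O[Si](C(C)C)(C(C)C)C(C)C)c1[C@H](C=C)NC
F0 | step 9 | none | none
F8 | step 11 | (S)-2-[2-methoxy-4-(methoxymethoxy)-6-(triisopropylsilyloxy)phenyl]-1-methylpiperidine | COc1cc(OCOC)cc(O[Si](C(C)C)(C(C)C)C(C)C)c1[C@@H]3CCCCN3C
F9 | step 11 | (S)-2-[3-iodo-2-methoxy-4-(methoxymethoxy)-6-(triisopropylsilyloxy)phenyl]-1-methylpiperidine | COc1c(I)c(OCOC)cc(O[Si](C(C)C)(C(C)C)C(C)C)c1[C@@H]3CCCCN3C
F0 | step 12 | none | none
A1 | alternative 1 | 1-{2,4-bis(benzoyloxy)-6-methoxy-5-[(S)-1-methylpiperidin-2-yl]phenyl}-2-(triphenylphosphoranylidene)ethan-1-one | COc1c([C@@H]2CCCCN2C)c(OC(=O)c2ccccc2)cc(OC(=O)c2ccccc2)c1C(=O)C=P(c1ccccc1)(c1ccccc1)c1ccccc1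
A2 | alternative 1 | 7-(benzoyloxy)-5-methoxy-6-[(S)-1-methylpiperidin-2-yl]flavone | COc1c([C@@H]2CCCCN2C)c(OC(=O)c3ccccc3)cc4oc(-c5ccccc5)cc(=O)c14
A3 | alternative 2 | methyl 2-{3-[2-((S)-1-(tert-butoxycarbonyl)piperidin-2-yl)acetyl]-4-oxo-6-phenyl-4H-pyran-2-yl}acetate | COC(=O)Cc1oc(-c2ccccc2)cc(=O)c1C(=O)C[C@@H]1CCCCN1C(=O)OC(C)(C)C
A4 | alternative 2 | 5,7-dihydroxy-6-[(S)-1-(tert-butoxycarbonyl)piperidin-2-yl]flavone | Oc1c([C@@H]2CCCCN2C(=O)OC(C)(C)C)c(O)cc2oc(-c3ccccc3)cc(=O)c12
A5 | alternative 3 | 5-methoxy-6-[(S)-1-methylpiperidin-2-yl]-7-(triisopropylsilyloxy)flavone (identical with 18) | COc1c([C@@H]2CCCCN2C)c(O[Si](C(C)C)(C(C)C)C(C)C)cc2oc(-c3ccccc3)cc(=O)c12
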